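The synthesis rests on disconnecting the C9–C10 bond of ring B. In the key step a tertiary carbinol at C10 of a preformed ring A is ionised and the cation is captured by C9 of a (Z)-allylsilane. This closes ring B, creates the quaternary C10 and the C9 stereocentres, and unveils the C8=C17 exocyclic methylene in one operation. The step exploits the homoallylic relation between quaternary C10 and the C8(17) methylene of ring B. Its precursor is a monocyclic cyclohexanol ester whose C5 side chain carries the C6 acetate, the allylsilane and a (Z)-vinyl iodide; C4 comes from catalytic conjugate addition, C5 and C6 from lactone-controlled equilibration.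

Key step: step 12

Remark: labdane numbering (C1–C20) is used for all intermediates. Compounds 1, 2 and 10 are taken as commercial. The enantiomer of the chiral ligand in step 7 is the one that gives (S) at C4. The C10 configuration of 14–17 is lost in step 12 and does not affect the outcome.

Step 1
Reactants: 1 2,3-dihydrofuran; 2 tert-butyl(2-iodoethoxy)dimethylsilane
Product: 4 tert-butyl[2-(4,5-dihydrofuran-2-yl)ethoxy]dimethylsilane, via 5-lithio-2,3-dihydrofuran 3 (not isolated)
Conditions: t-BuLi, THF/pentane, −78 → 0 °C; then 2, −30 → 23 °C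
Reagents that add atoms: none
Why: Deprotonation of the vinylic C–H next to the ring oxygen gives the lithiated enol ether, which is alkylated by the primary iodide in an SN2 reaction (alkylation of a metallated cyclic enol ether); no stereocentre is formed.

Step 2
Reactants: 4 tert-butyl[2-(4,5-dihydrofuran-2-yl)ethoxy]dimethylsilane
Product: 5 (3Z)-6-[(tert-butyldimethylsilyl)oxy]-4-[(trimethylsilyl)methyl]hex-3-en-1-ol
Conditions: Me3SiCH2MgCl, NiCl2(PPh3)2 (cat.), toluene, 100 °C
Reagents that add atoms: (trimethylsilyl)methylmagnesium chloride C[Si](C)(C)C[Mg]Cl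
Why: The nickel-catalysed Kumada-type coupling of a Grignard reagent with the vinylic C–O bond of a dihydrofuran (Wenkert coupling) replaces the ring oxygen by CH2SiMe3 with retention, so the ring fixes the (Z) geometry of the C8=C9 allylsilane (CH2SiMe3 cis to C11) and releases the C12 hydroxyl.

Step 3
Reactants: 5 (3Z)-6-[(tert-butyldimethylsilyl)oxy]-4-[(trimethylsilyl)methyl]hex-3-en-1-ol
Product: 6 (3Z)-6-[(tert-butyldimethylsilyl)oxy]-4-[(trimethylsilyl)methyl]hex-3-enal
Conditions: Dess–Martin periodinane, NaHCO3, CH2Cl2, 0 °C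
Reagents that add atoms: none
Why: Dess–Martin oxidation converts the primary alcohol into the aldehyde under buffered, non-basic conditions that should leave the allylsilane and the β,γ-double bond in place.

Step 4
Reactants: 6 (3Z)-6-[(tert-butyldimethylsilyl)oxy]-4-[(trimethylsilyl)methyl]hex-3-enal
Product: 7 tert-butyl{[(3Z,6Z)-7-iodo-3-[(trimethylsilyl)methyl]octa-3,6-dien-1-yl]oxy}dimethylsilane
Conditions: [Ph3PEt]I, n-BuLi, THF, 23 °C; I2, −78 °C; NaHMDS, −20 °C; then 6, −78 → −20 °C
Reagents that add atoms: ethyltriphenylphosphonium iodide CC[P+](c1ccccc1)(c1ccccc1)c1ccccc1.[I-]; iodine II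
Why: The Stork–Zhao-type Wittig olefination with the α-iodo ylide made in the flask runs through the kinetically favoured cis-oxaphosphetane and should give the (Z)-2-iodoalkene, which fixes the later C12=C13 geometry (iodine cis to C11).

Step 5
Reactants: 7 tert-butyl{[(3Z,6Z)-7-iodo-3-[(trimethylsilyl)methyl]octa-3,6-dien-1-yl]oxy}dimethylsilane
Product: 8 (3Z,6Z)-7-iodo-3-[(trimethylsilyl)methyl]octa-3,6-dien-1-ol
Conditions: TBAF, AcOH, THF, 0 → 23 °C
Reagents that add atoms: none
Why: Fluoride cleaves the primary silyl ether (desilylation), and the acetic acid buffer keeps the medium non-basic so that the allylsilane and the vinyl iodide should survive.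

Step 6
Reactants: 8 (3Z,6Z)-7-iodo-3-[(trimethylsilyl)methyl]octa-3,6-dien-1-ol
Product: 9 (3Z,6Z)-7-iodo-3-[(trimethylsilyl)methyl]octa-3,6-dienal
Conditions: Dess–Martin periodinane, NaHCO3, CH2Cl2, 0 °C; used at once
Reagents that add atoms: none
Why: A second buffered Dess–Martin oxidation gives the β,γ-unsaturated aldehyde, which is used immediately to avoid migration of the double bond into conjugation.

Step 7
Reactants: 10 methyl 3-oxocyclohex-1-ene-1-carboxylate; 9 (3Z,6Z)-7-iodo-3-[(trimethylsilyl)methyl]octa-3,6-dienal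
Product: 12 methyl (1S,2S)-2-[(1S,3Z,6Z)-1-hydroxy-7-iodo-3-[(trimethylsilyl)methyl]octa-3,6-dien-1-yl]-1-methyl-3-oxocyclohexane-1-carboxylate, via methylzinc enolate 11 (not isolated)
Conditions: Me2Zn, (CuOTf)2·C6H6 (cat.), chiral sulfonate-bearing imidazolinium salt (carbene precursor, cat.), t-BuOMe, −30 °C; then 9, −78 °C
Reagents that add atoms: dimethylzinc C[Zn]C
Why: Copper-catalysed enantioselective conjugate addition of Me2Zn to the β-ester enone sets the quaternary C4 (S) under catalyst control and gives the C5 zinc enolate regiospecifically, which adds to 9 through a Zimmerman–Traxler aldol transition state on the face opposite the pseudo-axial ester, so that C6 (S) is set and C5 is formed in a provisional (anti-aldol) configuration that step 8 corrects.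

Step 8
Reactants: 12 methyl (1S,2S)-2-[(1S,3Z,6Z)-1-hydroxy-7-iodo-3-[(trimethylsilyl)methyl]octa-3,6-dien-1-yl]-1-methyl-3-oxocyclohexane-1-carboxylate (with its minor C5/C6 diastereomers)
Product: 13 (3S,3aR,7aS)-3-[(2Z,5Z)-6-iodo-2-[(trimethylsilyl)methyl]hepta-2,5-dien-1-yl]-7a-methylhexahydro-2-benzofuran-1,4-dione (cis-fused keto γ-lactone, C7 chain on the convex face)
Conditions: DBU (0.2 equiv), toluene, 23 → 40 °C
Reagents that add atoms: none
Why: Under catalytic base C5 epimerises through the ketone enolate, the C6 hydroxyl lactonises onto the now cis C19 ester, and any C6 epimer equilibrates by reversible β-elimination and oxa-Michael re-addition of the carboxylate, so the material should collect in the thermodynamically preferred cis-fused γ-lactone with C7 trans to C10, which carries the C4, C5 and C6 configuration of the target.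

Step 9
Reactants: 13 (3S,3aR,7aS)-3-[(2Z,5Z)-6-iodo-2-[(trimethylsilyl)methyl]hepta-2,5-dien-1-yl]-7a-methylhexahydro-2-benzofuran-1,4-dione
Product: 14 (3S,3aR,4R,7aS)-4-hydroxy-3-[(2Z,5Z)-6-iodo-2-[(trimethylsilyl)methyl]hepta-2,5-dien-1-yl]-4,7a-dimethylhexahydro-2-benzofuran-1(3H)-one
Conditions: MeMgBr, CeCl3, THF, −78 °C
Reagents that add atoms: methylmagnesium bromide C[Mg]Br
Why: The organocerium reagent formed from MeMgBr and CeCl3 adds 1,2 to the ketone chemoselectively (no enolisation, lactone and vinyl iodide untouched) from the convex α face, which should place the C10 hydroxyl cis to the lactone.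

Step 10
Reactants: 14 (3S,3aR,4R,7aS)-4-hydroxy-3-[(2Z,5Z)-6-iodo-2-[(trimethylsilyl)methyl]hepta-2,5-dien-1-yl]-4,7a-dimethylhexahydro-2-benzofuran-1(3H)-one
Product: 16 methyl (1S,2R,3R)-3-hydroxy-2-[(1S,3Z,6Z)-1-hydroxy-7-iodo-3-[(trimethylsilyl)methyl]octa-3,6-dien-1-yl]-1,3-dimethylcyclohexane-1-carboxylate, via lithium carboxylate 15 (not isolated)
Conditions: LiOH·H2O, THF/H2O, 23 °C; evaporation; MeI, DMF, 0 → 23 °C
Reagents that add atoms: lithium hydroxide [Li+].[OH-]; iodomethane CI
Why: Saponification opens the γ-lactone to the hydroxy carboxylate, and SN2 methylation of the carboxylate with MeI restores the C19 methyl ester without an acidic stage that would close the lactone again; no stereocentre is touched.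

Step 11
Reactants: 16 methyl (1S,2R,3R)-3-hydroxy-2-[(1S,3Z,6Z)-1-hydroxy-7-iodo-3-[(trimethylsilyl)methyl]octa-3,6-dien-1-yl]-1,3-dimethylcyclohexane-1-carboxylate
Product: 17 methyl (1S,2R,3R)-2-[(1S,3Z,6Z)-1-acetoxy-7-iodo-3-[(trimethylsilyl)methyl]octa-3,6-dien-1-yl]-3-hydroxy-1,3-dimethylcyclohexane-1-carboxylate
Conditions: Ac2O, pyridine, DMAP (cat.), CH2Cl2, 0 °C
Reagents that add atoms: acetic anhydride CC(=O)OC(C)=O
Why: DMAP-catalysed acylation acetylates the secondary C6 hydroxyl much faster than the hindered tertiary C10 hydroxyl reacts or the lactone re-forms; no stereocentre is touched.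

Step 12
Reactants: 17 methyl (1S,2R,3R)-2-[(1S,3Z,6Z)-1-acetoxy-7-iodo-3-[(trimethylsilyl)methyl]octa-3,6-dien-1-yl]-3-hydroxy-1,3-dimethylcyclohexane-1-carboxylate
Product: 18 methyl (1S,4aR,5S,8S,8aR)-8-acetoxy-5-[(2Z)-3-iodobut-2-en-1-yl]-1,4a-dimethyl-6-methylidenedecahydronaphthalene-1-carboxylate
Conditions: SnCl4, 2,6-di-tert-butylpyridine (0.2 equiv), CH2Cl2, −78 °C
Reagents that add atoms: none
Why: SnCl4 ionises the tertiary C10 carbinol, the ring A cation is captured by C9 of the (Z)-allylsilane, and the β-silyl cation at C8 loses the silyl group to give the C8=C17 exocyclic methylene regiospecifically; the closest known reaction types are the allylsilane-terminated cation–olefin cyclisation and the Lewis-acid allylation of tertiary carbinols by allylsilanes. Ring B closes in a 6-endo-trig mode (C8 and C9 both end up in the ring) through a chair transition state in which the C5–C6 bond is equatorial on ring A and the C6 acetate is equatorial. C10 is set by attack of C9 on the α face, because this leads to the trans-decalin chair and because the axial C19 ester, which can bond reversibly to the cation as a bridged lactonium ion, covers the β face, so the C10 methyl becomes β-axial. C9 is set by the (Z) geometry of the allylsilane, which holds C11 trans to C7 and therefore equatorial (β) in the chair. The step needs capture of the cation to outrun proton loss, protodesilylation and acetate participation; the low temperature, the hindered base and the preferred C5–C6 rotamer, in which C7 is gauche and the acetate oxygen anti to C10, should secure this.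

Step 13
Reactants: 18 methyl (1S,4aR,5S,8S,8aR)-8-acetoxy-5-[(2Z)-3-iodobut-2-en-1-yl]-1,4a-dimethyl-6-methylidenedecahydronaphthalene-1-carboxylate
Product: 19 methyl (1S,4aR,5S,8S,8aR)-8-acetoxy-1,4a-dimethyl-6-methylidene-5-[(2Z)-3-methylpenta-2,4-dien-1-yl]decahydronaphthalene-1-carboxylate
Conditions: CH2=CHSnBu3, Pd(PPh3)4 (cat.), CuI (cat.), DMF, 23 °C
Reagents that add atoms: tributyl(vinyl)stannane C=C[Sn](CCCC)(CCCC)CCCC
Why: Stille cross-coupling of the vinyl iodide with the vinylstannane proceeds with retention of the alkene geometry and should give the (12Z)-diene without affecting the acetate, the ester or the exocyclic methylene.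

Compound list
1 | 2,3-dihydrofuran | C1=COCC1 | starting material
2 | tert-butyl(2-iodoethoxy)dimethylsilane | CC(C)(C)[Si](C)(C)OCCI | starting material
3 | 5-lithio-2,3-dihydrofuran | [Li]C1=CCCO1 | intermediate
4 | tert-butyl[2-(4,5-dihydrofuran-2-yl)ethoxy]dimethylsilane | CC(C)(C)[Si](C)(C)OCCC1=CCCO1 | intermediate
5 | (3Z)-6-[(tert-butyldimethylsilyl)oxy]-4-[(trimethylsilyl)methyl]hex-3-en-1-ol | CC(C)(C)[Si](C)(C)OCC/C(C[Si](C)(C)C)=C/CCO | intermediate
6 | (3Z)-6-[(tert-butyldimethylsilyl)oxy]-4-[(trimethylsilyl)methyl]hex-3-enal | CC(C)(C)[Si](C)(C)OCC/C(C[Si](C)(C)C)=C/CC=O | intermediate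
7 | tert-butyl{[(3Z,6Z)-7-iodo-3-[(trimethylsilyl)methyl]octa-3,6-dien-1-yl]oxy}dimethylsilane | CC(C)(C)[Si](C)(C)OCC/C(C[Si](C)(C)C)=C/C/C=C(\I)C | intermediate
8 | (3Z,6Z)-7-iodo-3-[(trimethylsilyl)methyl]octa-3,6-dien-1-ol | OCC/C(C[Si](C)(C)C)=C/C/C=C(\I)C | intermediate
9 | (3Z,6Z)-7-iodo-3-[(trimethylsilyl)methyl]octa-3,6-dienal | O=CC/C(C[Si](C)(C)C)=C/C/C=C(\I)C | intermediate
10 | methyl 3-oxocyclohex-1-ene-1-carboxylate | COC(=O)C1=CC(=O)CCC1 | starting material
11 | methylzinc enolate of methyl (1S)-1-methyl-3-oxocyclohexane-1-carboxylate (C5 enolate) | C[Zn]OC1=C[C@@](C)(C(=O)OC)CCC1 | intermediate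
12 | methyl (1S,2S)-2-[(1S,3Z,6Z)-1-hydroxy-7-iodo-3-[(trimethylsilyl)methyl]octa-3,6-dien-1-yl]-1-methyl-3-oxocyclohexane-1-carboxylate (anti aldol, side chain trans to the ester) | I/C(C)=C\C/C=C(\C[Si](C)(C)C)C[C@H](O)[C@H]1C(=O)CCC[C@]1(C)C(=O)OC | intermediate
13 | (3S,3aR,7aS)-3-[(2Z,5Z)-6-iodo-2-[(trimethylsilyl)methyl]hepta-2,5-dien-1-yl]-7a-methylhexahydro-2-benzofuran-1,4-dione (cis-fused, C7 chain cis to H5) | I/C(C)=C\C/C=C(\C[Si](C)(C)C)C[C@@H]1OC(=O)[C@@]2(C)CCCC(=O)[C@@H]12 | intermediate
14 | (3S,3aR,4R,7aS)-4-hydroxy-3-[(2Z,5Z)-6-iodo-2-[(trimethylsilyl)methyl]hepta-2,5-dien-1-yl]-4,7a-dimethylhexahydro-2-benzofuran-1(3H)-one (hydroxyl cis to the lactone) | I/C(C)=C\C/C=C(\C[Si](C)(C)C)C[C@@H]1OC(=O)[C@@]2(C)CCC[C@@](C)(O)[C@@H]12 | intermediate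
15 | lithium (1S,2R,3R)-3-hydroxy-2-[(1S,3Z,6Z)-1-hydroxy-7-iodo-3-[(trimethylsilyl)methyl]octa-3,6-dien-1-yl]-1,3-dimethylcyclohexane-1-carboxylate | I/C(C)=C\C/C=C(\C[Si](C)(C)C)C[C@H](O)[C@@H]1[C@](C)(O)CCC[C@]1(C)C(=O)[O-].[Li+] | intermediate
16 | methyl (1S,2R,3R)-3-hydroxy-2-[(1S,3Z,6Z)-1-hydroxy-7-iodo-3-[(trimethylsilyl)methyl]octa-3,6-dien-1-yl]-1,3-dimethylcyclohexane-1-carboxylate | I/C(C)=C\C/C=C(\C[Si](C)(C)C)C[C@H](O)[C@@H]1[C@](C)(O)CCC[C@]1(C)C(=O)OC | intermediate
17 | methyl (1S,2R,3R)-2-[(1S,3Z,6Z)-1-acetoxy-7-iodo-3-[(trimethylsilyl)methyl]octa-3,6-dien-1-yl]-3-hydroxy-1,3-dimethylcyclohexane-1-carboxylate | I/C(C)=C\C/C=C(\C[Si](C)(C)C)C[C@H](OC(C)=O)[C@@H]1[C@](C)(O)CCC[C@]1(C)C(=O)OC | intermediate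
18 | methyl (1S,4aR,5S,8S,8aR)-8-acetoxy-5-[(2Z)-3-iodobut-2-en-1-yl]-1,4a-dimethyl-6-methylidenedecahydronaphthalene-1-carboxylate | I/C(C)=C\C[C@H]1C(=C)C[C@H](OC(C)=O)[C@@H]2[C@]1(C)CCC[C@]2(C)C(=O)OC | intermediate
19 | methyl (1S,4aR,5S,8S,8aR)-8-acetoxy-1,4a-dimethyl-6-methylidene-5-[(2Z)-3-methylpenta-2,4-dien-1-yl]decahydronaphthalene-1-carboxylate (methyl 6α-acetoxy-cis-communate) | C=C/C(C)=C\C[C@H]1C(=C)C[C@H](OC(C)=O)[C@@H]2[C@]1(C)CCC[C@]2(C)C(=O)OC | target

Total step count: 13. Longest linear sequence: 13 steps (steps 1–13; compound 10 enters at step 7).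

Steps most likely to fail

Step 12. The C10 cation may lose a proton to ring A alkenes, and the acid so released may protodesilylate the allylsilane. The neighbouring ester may also trap the cation and lose its methyl group, or closure may run through the cis-decalin transition state. The fallback sets out from 13 and returns at 18; it makes the same cation without Lewis or protic acid. Ketone 13 is methylenated under non-basic Takai–Lombardo conditions (Zn, CH2Br2, TiCl4) to the methylidene lactone F1. LiOH opens the lactone to the lithium hydroxy carboxylate F2, MeI gives the hydroxy ester F3, and Ac2O/DMAP gives the acetate F4. Hydrogen-atom transfer to the 1,1-disubstituted C10=C20 alkene of F4, followed by oxidation of the tertiary radical (radical–polar crossover), then generates the cation with a non-nucleophilic counter-ion. The reagents are [N,N′-bis(3,5-di-tert-butylsalicylidene)-1,2-cyclohexanediaminato]cobalt as catalyst (divalent cobalt), N-fluoro-2,4,6-trimethylpyridinium tetrafluoroborate and PhSiH3. Capture by the allylsilane gives 18.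

Step 8. The open enone formed during equilibration may isomerise irreversibly (double-bond migration towards the allylsilane alkene), retro-aldol cleavage may release the labile aldehyde, or the thermodynamic preference may be too small. The fallback sets out from 12 and returns at 13; it sets C6 under catalyst control instead. The diastereomers of 12 are dehydrated with the Burgess reagent to the (Z)-alkylidene ketone F5. Copper-catalysed enantioselective conjugate borylation (B2pin2, CuCl, NaOt-Bu, one enantiomer of BINAP, MeOH) gives the β-boryl ketone F6, and NaBO3 oxidises it with retention to the β-hydroxy ketone F7. A weak base (Et3N, 2-hydroxypyridine, toluene) then closes the lactone to 13.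

Step 7. The zinc enolate may enolise or isomerise the β,γ-unsaturated aldehyde 9 instead of adding to it, and the sluggish conjugate addition of Me2Zn may be incomplete when the aldehyde is introduced. The fallback sets out from 10 and returns at 12; it separates the two events. The conjugate addition is run alone and the zinc enolate is trapped with TMSOTf as the silyl enol ether F8. After purification, F8 is joined to 9 in a Mukaiyama aldol addition (BF3·OEt2, CH2Cl2, −78 °C) to give 12.

Further compounds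
F1 | step 12 | (3S,3aR,7aS)-3-[(2Z,5Z)-6-iodo-2-[(trimethylsilyl)methyl]hepta-2,5-dien-1-yl]-7a-methyl-4-methylidenehexahydro-2-benzofuran-1(3H)-one | I/C(C)=C\C/C=C(\C[Si](C)(C)C)C[C@@H]1OC(=O)[C@@]2(C)CCCC(=C)[C@@H]12
F2 | step 12 | lithium (1S,2R)-2-[(1S,3Z,6Z)-1-hydroxy-7-iodo-3-[(trimethylsilyl)methyl]octa-3,6-dien-1-yl]-1-methyl-3-methylidenecyclohexane-1-carboxylate | I/C(C)=C\C/C=C(\C[Si](C)(C)C)C[C@H](O)[C@@H]1C(=C)CCC[C@]1(C)C(=O)[O-].[Li+]
F3 | step 12 | methyl (1S,2R)-2-[(1S,3Z,6Z)-1-hydroxy-7-iodo-3-[(trimethylsilyl)methyl]octa-3,6-dien-1-yl]-1-methyl-3-methylidenecyclohexane-1-carboxylate | I/C(C)=C\C/C=C(\C[Si](C)(C)C)C[C@H](O)[C@@H]1C(=C)CCC[C@]1(C)C(=O)OC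
F4 | step 12 | methyl (1S,2R)-2-[(1S,3Z,6Z)-1-acetoxy-7-iodo-3-[(trimethylsilyl)methyl]octa-3,6-dien-1-yl]-1-methyl-3-methylidenecyclohexane-1-carboxylate | I/C(C)=C\C/C=C(\C[Si](C)(C)C)C[C@H](OC(C)=O)[C@@H]1C(=C)CCC[C@]1(C)C(=O)OC
F5 | step 8 | methyl (1S,2Z)-2-[(3Z,6Z)-7-iodo-3-[(trimethylsilyl)methyl]octa-3,6-dien-1-ylidene]-1-methyl-3-oxocyclohexane-1-carboxylate | COC(=O)[C@@]1(C)CCCC(=O)/C1=C\C/C(C[Si](C)(C)C)=C/C/C=C(\I)C
F6 | step 8 | methyl (1S,2S)-2-[(1S,3Z,6Z)-7-iodo-1-(4,4,5,5-tetramethyl-1,3,2-dioxaborolan-2-yl)-3-[(trimethylsilyl)methyl]octa-3,6-dien-1-yl]-1-methyl-3-oxocyclohexane-1-carboxylate (boron in the place of the C6 oxygen) | I/C(C)=C\C/C=C(\C[Si](C)(C)C)C[C@H](B1OC(C)(C)C(C)(C)O1)[C@@H]1C(=O)CCC[C@]1(C)C(=O)OC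
F7 | step 8 | methyl (1S,2R)-2-[(1S,3Z,6Z)-1-hydroxy-7-iodo-3-[(trimethylsilyl)methyl]octa-3,6-dien-1-yl]-1-methyl-3-oxocyclohexane-1-carboxylate | I/C(C)=C\C/C=C(\C[Si](C)(C)C)C[C@H](O)[C@@H]1C(=O)CCC[C@]1(C)C(=O)OC
F8 | step 7 | methyl (1S)-1-methyl-3-[(trimethylsilyl)oxy]cyclohex-2-ene-1-carboxylate | C[Si](C)(C)OC1=C[C@@](C)(C(=O)OC)CCC1
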